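**Retrosynthetic overview**

1. Feature: in ring A of unit 1 (the 6-linked flavone) the axis carbon C6 lies between the oxygen-bearing C5 and C7, and in ring A of unit 2 (the 8-linked flavone) the axis carbon C8'' lies between C7'' and C8a''. The C6–C8'' axis is therefore the central sp3–sp3 bond of a 1,1,2,2-tetraacylethane, and each ring A is a malonyl C3 unit joined to an acetone 1,3-dianion C3 unit.
2. Both rings C (O1–C2 and C4–C4a in each unit) are disconnected to biphenyl-2,2',4,4',6,6'-hexol and two molecules of ethyl 4-methoxybenzoylacetate (thermal Mentzer condensation). The 6,6''- and 8,8''-linked isomers formed alongside are drawn into the 6,8''-linked target by Wessely–Moser equilibration in the same step.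
3. The hexol is traced to its 3,3',5,5'-tetraethyl ester by saponification and decarboxylation.
4. Both rings A are disconnected at C4a–C5, C7–C8, C6''–C7'' and C4a''–C8a'' to tetraethyl ethane-1,1,2,2-tetracarboxylate and two molecules of diethyl 3-oxopentanedioate (double [3+3], fourfold Claisen condensation).
5. Order of ring formation: rings A of both units together (step 1), then rings C of both units together (step 3); rings B are bought with the ketoester.

Key step: step 1

Remark: the SMILES fixes no configuration at the C6–C8'' axis, so the target is taken as the racemic pair of atropisomers; the molecule has no stereocentre.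

**Route**

Step 1
Reactants: 1 tetraethyl ethane-1,1,2,2-tetracarboxylate; 2 diethyl 3-oxopentanedioate (diethyl 1,3-acetonedicarboxylate)
Product: 4 tetraethyl 2,2',4,4',6,6'-hexahydroxybiphenyl-3,3',5,5'-tetracarboxylate, via mono-annulated arylmalonate 3 (not isolated)
Conditions: NaOEt (4.5 equiv), xylene, 140 °C, 2 (2.3 equiv) added over 6 h, EtOH distilled off; then 2 M HCl, 0 °C
Reagents that add atoms: none
Why: Proposed new method: the enolate of 2 (Na+ counter-ion) should acylate at one ester of a malonate end of 1 (directly, or through the ethoxycarbonylketene that the malonate anion can form by E1cB loss of ethoxide at 140 °C), after which the second methylene of the same keto diester attacks the geminal ester and the cyclohexane-1,3,5-trione enolises irreversibly to the phloroglucinolate of 3, the sequence then repeating at the other malonate end to give 4. The closest known reaction type is the sodium-mediated Claisen–Dieckmann condensation of diethyl malonate with diethyl 3-oxopentanedioate to diethyl 2,4,6-trihydroxyisophthalate, which here has to run twice on malonate carbons that already carry a carbon substituent. Each ring A closes by a 6-(enolexo)-exo-trig Dieckmann-type acylation, the four new bonds being C4a–C5 and C7–C8 of unit 1 and C6''–C7'' and C4a''–C8a'' of unit 2 in target numbering. No stereocentre is formed, and the axis of 4 carries identical ortho substituents on both rings and is not stereogenic. The selectivity needed is cross-condensation over self-condensation of 2, which slow addition of 2 to hot 1 and base, continuous removal of ethanol and the drain into the aromatic polyphenolate should secure; the fourfold symmetry of 1 leaves no regiochemical choice.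

Step 2
Reactants: 4 tetraethyl 2,2',4,4',6,6'-hexahydroxybiphenyl-3,3',5,5'-tetracarboxylate
Product: 6 biphenyl-2,2',4,4',6,6'-hexol, via tetracarboxylic acid 5 (not isolated)
Conditions: aq. NaOH (excess), Na2S2O4 (cat.), argon, reflux; then AcOH to pH 4–5, 60 °C
Reagents that add atoms: none
Why: Ester saponification followed by protodecarboxylation: the 2,4,6-trihydroxybenzoic acid units of 5 lose CO2 under mild conditions through their ring-protonated cyclohexadienone tautomers, exclusion of oxygen protects the electron-rich hexaphenolate, and the weakly acidic finish avoids acid-catalysed cyclodehydration of the 2,2'-diol to a dibenzofuran; no stereocentre is formed.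

Step 3
Reactants: 6 biphenyl-2,2',4,4',6,6'-hexol; 7 ethyl 3-(4-methoxyphenyl)-3-oxopropanoate
Product: 11 5,7-dihydroxy-6-[5,7-dihydroxy-2-(4-methoxyphenyl)-4-oxo-4H-chromen-8-yl]-2-(4-methoxyphenyl)-4H-chromen-4-one (the target), via bis(1,3-diketone) 8 (not isolated), via bis-6-linked biflavone 9 (not isolated), via bis-8-linked biflavone 10 (not isolated)
Conditions: 7 (3 equiv), neat, 240–250 °C, argon, EtOH and H2O distilled off; cooled melt triturated (Et2O); then 2 M HCl, dioxane/H2O, reflux, argon; chromatography (silica gel, then Sephadex LH-20), fractions of 9 and 10 returned to the HCl stage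
Reagents that add atoms: none
Why: Mentzer pyrone synthesis followed by Wessely–Moser equilibration: at 240–250 °C ketoester 7 loses ethanol to an aroylketene that C-acylates the one free position of each electron-rich ring (C3 and C5 are equivalent, as are C3' and C5') to give 8, whose two cyclodehydrations through the hydroxyl para or ortho to the axis should give the 6,8''-linked target 11 together with the 6,6''-linked 9 (two para closures) and the 8,8''-linked 10 (two ortho closures), and hot aqueous HCl then reopens the 5-hydroxypyranone rings by hydration at C2 to the aryl 1,3-diketones so that 9 and 10 can reclose through the other ortho hydroxyl and the mixture should settle at the equilibrium in which the mixed isomer 11 carries double statistical weight, HCl being chosen over HI so that both aryl methyl ethers are kept; no stereocentre is formed.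

**Compound list**

1 | tetraethyl ethane-1,1,2,2-tetracarboxylate | CCOC(=O)C(C(=O)OCC)C(C(=O)OCC)C(=O)OCC | starting material
2 | diethyl 3-oxopentanedioate (diethyl 1,3-acetonedicarboxylate) | CCOC(=O)CC(=O)CC(=O)OCC | starting material
3 | diethyl 5-[bis(ethoxycarbonyl)methyl]-2,4,6-trihydroxybenzene-1,3-dicarboxylate (mono-annulated arylmalonate) | CCOC(=O)C(C(=O)OCC)c1c(O)c(C(=O)OCC)c(O)c(C(=O)OCC)c1O | intermediate
4 | tetraethyl 2,2',4,4',6,6'-hexahydroxybiphenyl-3,3',5,5'-tetracarboxylate | CCOC(=O)c1c(O)c(C(=O)OCC)c(O)c(-c2c(O)c(C(=O)OCC)c(O)c(C(=O)OCC)c2O)c1O | intermediate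
5 | 2,2',4,4',6,6'-hexahydroxybiphenyl-3,3',5,5'-tetracarboxylic acid | OC(=O)c1c(O)c(C(=O)O)c(O)c(-c2c(O)c(C(=O)O)c(O)c(C(=O)O)c2O)c1O | intermediate
6 | biphenyl-2,2',4,4',6,6'-hexol | Oc1cc(O)c(-c2c(O)cc(O)cc2O)c(O)c1 | intermediate
7 | ethyl 3-(4-methoxyphenyl)-3-oxopropanoate | CCOC(=O)CC(=O)c1ccc(OC)cc1 | starting material
8 | 3,3'-bis[3-(4-methoxyphenyl)-3-oxopropanoyl]biphenyl-2,2',4,4',6,6'-hexol | COc1ccc(C(=O)CC(=O)c2c(O)cc(O)c(-c3c(O)cc(O)c(C(=O)CC(=O)c4ccc(OC)cc4)c3O)c2O)cc1 | intermediate
9 | 6,6'-bi[5,7-dihydroxy-2-(4-methoxyphenyl)-4H-chromen-4-one] (6,6''-linked isomer) | COc1ccc(-c2cc(=O)c3c(O)c(-c4c(O)cc5oc(-c6ccc(OC)cc6)cc(=O)c5c4O)c(O)cc3o2)cc1 | intermediate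
10 | 8,8'-bi[5,7-dihydroxy-2-(4-methoxyphenyl)-4H-chromen-4-one] (8,8''-linked isomer) | COc1ccc(-c2cc(=O)c3c(O)cc(O)c(-c4c(O)cc(O)c5c(=O)cc(-c6ccc(OC)cc6)oc45)c3o2)cc1 | intermediate
11 | 5,7-dihydroxy-6-[5,7-dihydroxy-2-(4-methoxyphenyl)-4-oxo-4H-chromen-8-yl]-2-(4-methoxyphenyl)-4H-chromen-4-one (6,8''-linked; 4',4'''-di-O-methylagathisflavone) | COc1ccc(-c2cc(=O)c3c(O)c(-c4c(O)cc(O)c5c(=O)cc(-c6ccc(OC)cc6)oc45)c(O)cc3o2)cc1 | target

**Step count**

Total step count: 3. Longest linear sequence: 3 (steps 1–3).

**Steps most likely to fail**

Step 1 (proposed new method). Self-condensation of 2 may outrun acylation at the hindered and largely deprotonated malonate ends of 1, or the sequence may stop after one ring at the stage of 3. The fallback gives up the [3+3] construction and uses known biaryl chemistry. It does not set out from a numbered compound of the route: compounds 1 and 2 are replaced by purchased 2-iodo-1,3,5-trimethoxybenzene F1. Ullmann homocoupling of the iodide (Cu powder, neat, 230 °C) should give 2,2',4,4',6,6'-hexamethoxybiphenyl F2. Cleavage of the six methyl ethers with BBr3 (CH2Cl2, −78 °C to room temperature, aqueous work-up under argon) should then give the hexol, so the fallback comes back to the route at compound 6 and bypasses steps 1 and 2.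

Step 3. At 240–250 °C the hexol may decompose or cyclodehydrate across the 2,2'-diol, the second ring may fail to condense, and coumarin formation of the Pechmann type may compete. In the acid stage the pyranone rings may open too slowly, or the sparingly soluble biflavones may stay out of solution, so that the isomer distribution is not corrected. The fallback sets out from compound 6 and builds the rings C below 130 °C through chalcones. Friedel–Crafts C-acylation of each ring with (E)-3-(4-methoxyphenyl)prop-2-enoyl chloride F3 (2.2 equiv, in BF3·OEt2 as solvent and promoter, 80 °C) should give 3,3'-bis[(E)-3-(4-methoxyphenyl)prop-2-enoyl]biphenyl-2,2',4,4',6,6'-hexol F4. Oxidative cyclisation (I2 cat., DMSO, 130 °C; oxa-Michael closure, then dehydrogenation) should then give the flavones as the same set of linkage isomers 9, 10 and 11. The crude mixture is put through the HCl stage and the chromatography of step 3, so the fallback comes back to the route at compound 11.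

Step 2. The hexaphenolate may be oxidised in hot alkali despite the exclusion of air, the last carboxyl group may be lost sluggishly, and the acidification may trigger cyclodehydration to a dibenzofuran. The fallback sets out from compound 4 and keeps the phenols masked while the four carboxyl groups are removed. O-Methylation (Me2SO4, K2CO3, acetone, reflux) should give tetraethyl 2,2',4,4',6,6'-hexamethoxybiphenyl-3,3',5,5'-tetracarboxylate F5. Saponification of the hindered esters (KOH, aq. DMSO, 100 °C; then HCl) should give 2,2',4,4',6,6'-hexamethoxybiphenyl-3,3',5,5'-tetracarboxylic acid F6. Protodecarboxylation of its 2,6-dimethoxybenzoic acid units (Ag2CO3 cat., AcOH cat., DMSO, 120 °C) should give 2,2',4,4',6,6'-hexamethoxybiphenyl F2, the compound also made in the fallback for step 1. Cleavage of the methyl ethers with BBr3 (CH2Cl2, −78 °C to room temperature, aqueous work-up under argon) then gives the hexol, so the fallback comes back to the route at compound 6.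

**Further compounds**

F1 | step 1 | 2-iodo-1,3,5-trimethoxybenzene (purchased) | COc1cc(OC)c(I)c(OC)c1
F2 | step 1 | 2,2',4,4',6,6'-hexamethoxybiphenyl | COc1cc(OC)c(-c2c(OC)cc(OC)cc2OC)c(OC)c1
F3 | step 3 | (E)-3-(4-methoxyphenyl)prop-2-enoyl chloride (purchased) | COc1ccc(/C=C/C(Cl)=O)cc1
F4 | step 3 | 3,3'-bis[(E)-3-(4-methoxyphenyl)prop-2-enoyl]biphenyl-2,2',4,4',6,6'-hexol | COc1ccc(/C=C/C(=O)c2c(O)cc(O)c(-c3c(O)cc(O)c(C(=O)/C=C/c4ccc(OC)cc4)c3O)c2O)cc1
F5 | step 2 | tetraethyl 2,2',4,4',6,6'-hexamethoxybiphenyl-3,3',5,5'-tetracarboxylate | CCOC(=O)c1c(OC)c(C(=O)OCC)c(OC)c(-c2c(OC)c(C(=O)OCC)c(OC)c(C(=O)OCC)c2OC)c1OC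
F6 | step 2 | 2,2',4,4',6,6'-hexamethoxybiphenyl-3,3',5,5'-tetracarboxylic acid | OC(=O)c1c(OC)c(C(=O)O)c(OC)c(-c2c(OC)c(C(=O)O)c(OC)c(C(=O)O)c2OC)c1OC
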